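**Retrosynthetic overview**
- The last bonds made are the C8'–O ester to the (S)-half-ester of 3-hydroxy-3-methylglutaric acid (from esterase desymmetrisation) and the cleavage of an allyl ester on the dienoic acid.
- The strategy rests on the vicinal pair C1' (tertiary carbinol carrying the dienoic chain) and C6' (quaternary, CH3 and C8'H2O) of the single cyclohexenone ring: with C8' as a formyl group this pair is a ketone–aldehyde aldol retron.
- The rest of the ring, C1'(=O)–C2'(CH3)=C3'H–C4'(=O), is then a cis-enedione, which is an oxidatively opened 2,3,5-trisubstituted furan.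
- Key disconnection C1'–C6': a proline-enamine 6-enolexo aldol of the acyclic trione-aldehyde 17 forms the only ring and both ring stereocentres in step 9.
- Furan 16 comes from 3-methylfurfural by C5 methallylation (later hydroborated and oxidised to the CH2CH(CH3)CHO arm) and a vinylogous aldol/lactone-opening sequence with methyl 3-methylbut-2-enoate, which sets the (2Z,4E)-diene.

Key step: step 9

Remark: the ring carries abscisic-acid numbers (C7' = CH3 on C2', C8' = oxygenated carbon on C6', C9' = CH3 on C6') and the acyclic precursor is numbered C1–C12 (C6 = C1', C7 = C2', C8 = C3', C9 = C4', C10 = C5', C11 = C6', C12 = C8'); pig liver esterase is assumed to give the (S)-half-ester, to be confirmed by correlation with mevalonolactone before use.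

**Step 1**
Reactants: 1 dimethyl 3-hydroxy-3-methylglutarate
Product: 2 (3S)-3-hydroxy-5-methoxy-3-methyl-5-oxopentanoic acid
Conditions: pig liver esterase, 0.1 M phosphate buffer pH 7.5 (pH-stat, 1 M NaOH), rt; then 1 M HCl to pH 2, EtOAc
Reagents that add atoms: water, O
Why: Esterase-catalysed desymmetrisation (enantiotopic-group-selective hydrolysis) of the prochiral diester should stop at the half-ester and set C3 as S through the enzyme's discrimination of the two CH2CO2CH3 arms; the ee is to be assayed by chiral HPLC and, if needed, raised by crystallising the 1-phenylethylammonium salt (amine enantiomer chosen to deposit the (S)-half-ester).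

**Step 2**
Reactants: 3 3-methylfuran-2-carbaldehyde
Product: 4 2-(3-methylfuran-2-yl)-1,3-dioxolane
Conditions: ethylene glycol, p-TsOH·H2O (cat.), toluene, Dean–Stark, reflux
Reagents that add atoms: ethylene glycol, OCCO
Why: Acid-catalysed acetalisation with azeotropic removal of water masks the aldehyde so that the ring can be metallated.

**Step 3**
Reactants: 4 2-(3-methylfuran-2-yl)-1,3-dioxolane; 5 3-bromo-2-methylprop-1-ene
Product: 8 3-methyl-5-(2-methylprop-2-en-1-yl)furan-2-carbaldehyde, via lithiated acetal 6 (not isolated), via methallylated acetal 7 (not isolated)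
Conditions: n-BuLi, THF, −78 → 0 °C; 5, −78 °C → rt; then 1 M HCl, THF, rt
Reagents that add atoms: water, O
Why: Alpha-lithiation of the furan at C5 (its only free alpha position), allylic substitution of the bromide by the furyllithium and mild hydrolysis of the labile furfural acetal should give the 5-methallyl aldehyde without touching the 1,1-disubstituted alkene.

**Step 4**
Reactants: 8 3-methyl-5-(2-methylprop-2-en-1-yl)furan-2-carbaldehyde; 9 methyl 3-methylbut-2-enoate
Product: 12 (2Z,4E)-3-methyl-5-[3-methyl-5-(2-methylprop-2-en-1-yl)furan-2-yl]penta-2,4-dienoic acid, via lithium dienolate 10 (not isolated), via dihydropyranone lactone 11 (not isolated)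
Conditions: LiN(iPr)2 (2.1 equiv), 9 (2.0 equiv), THF, −78 °C; 8, −78 °C → rt; KOtBu, 0 °C → rt; 1 M HCl to pH 3; dark
Reagents that add atoms: none
Why: Vinylogous aldol addition of the ester dienolate, lactonisation of the delta-alkoxide and base-induced E1cB opening of the 5,6-dihydropyran-2-one is the standard route to (2Z,4E)-3-methyldienoic acids: the lactone ring fixes the 2Z geometry and the new C4=C5 bond forms trans.

**Step 5**
Reactants: 12 (2Z,4E)-3-methyl-5-[3-methyl-5-(2-methylprop-2-en-1-yl)furan-2-yl]penta-2,4-dienoic acid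
Product: 14 (2Z,4E)-5-[5-(3-hydroxy-2-methylpropyl)-3-methylfuran-2-yl]-3-methylpenta-2,4-dienoic acid (racemic), via bis-boryl adduct 13 (not isolated)
Conditions: 9-BBN (2.5 equiv), THF, 0 °C → rt; then NaOH, H2O2, 0 °C; citric acid to pH 3; dark
Reagents that add atoms: hydrogen peroxide, OO
Why: Anti-Markovnikov hydroboration–oxidation: the first equivalent of 9-borabicyclo[3.3.1]nonane is taken up by the acid as an acyloxyborane that dialkylboranes reduce only slowly, the next adds to the 1,1-disubstituted alkene much faster than to the electron-poor conjugated diene or the furan, and the new stereocentre (racemic) is erased in step 9.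

**Step 6**
Reactants: 14 (2Z,4E)-5-[5-(3-hydroxy-2-methylpropyl)-3-methylfuran-2-yl]-3-methylpenta-2,4-dienoic acid
Product: 15 allyl (2Z,4E)-5-[5-(3-hydroxy-2-methylpropyl)-3-methylfuran-2-yl]-3-methylpenta-2,4-dienoate (racemic)
Conditions: allyl bromide, KHCO3, DMF, rt
Reagents that add atoms: allyl bromide, C=CCBr
Why: SN2 O-alkylation of the carboxylate; hydrogen carbonate does not deprotonate the primary alcohol, which should therefore stay free.

**Step 7**
Reactants: 15 allyl (2Z,4E)-5-[5-(3-hydroxy-2-methylpropyl)-3-methylfuran-2-yl]-3-methylpenta-2,4-dienoate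
Product: 16 allyl (2Z,4E)-3-methyl-5-[3-methyl-5-(2-methyl-3-oxopropyl)furan-2-yl]penta-2,4-dienoate (racemic)
Conditions: Dess–Martin periodinane, CH2Cl2, 0 °C → rt
Reagents that add atoms: none
Why: Dess–Martin oxidation of the primary alcohol to the aldehyde proceeds under neutral conditions that furan, dienoate and allyl ester tolerate.

**Step 8**
Reactants: 16 allyl (2Z,4E)-3-methyl-5-[3-methyl-5-(2-methyl-3-oxopropyl)furan-2-yl]penta-2,4-dienoate
Product: 17 allyl (2Z,4E,7Z)-3,7,11-trimethyl-6,9,12-trioxododeca-2,4,7-trienoate (racemic at C11)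
Conditions: dimethyldioxirane (1.05 equiv, acetone), −78 → −20 °C; evaporate cold, use at once
Reagents that add atoms: dimethyldioxirane, CC1(C)OO1
Why: Oxidative furan ring opening (oxygen transfer to the most electron-rich pi bond, then opening of the furan epoxide) gives the 2-ene-1,4-dione with the Z geometry inherited from the ring; one equivalent at low temperature should spare the aldehyde, the electron-poor dienoate and the allyl group.

**Step 9**
Reactants: 17 allyl (2Z,4E,7Z)-3,7,11-trimethyl-6,9,12-trioxododeca-2,4,7-trienoate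
Product: 18 allyl (2Z,4E)-5-[(1R,6R)-6-formyl-1-hydroxy-2,6-dimethyl-4-oxocyclohex-2-en-1-yl]-3-methylpenta-2,4-dienoate
Conditions: (R)-proline (30 mol%), DMF (0.02 M), 4 °C → rt, argon, dark; cold water/EtOAc work-up, used directly
Reagents that add atoms: none
Why: (R)-Proline condenses with the C12 aldehyde to an enamine that is planar at C11 (C6'), which erases the racemic alpha-methyl centre, and this enamine carbon adds to the C6 (C1') ketone while the carboxylic acid hydrogen-bonds to and protonates the developing alkoxide; hydrolysis of the iminium ion returns the catalyst. The closest known reaction type is the proline-catalysed intramolecular enolexo aldol cyclisation of dialdehydes and keto-aldehydes, and a secondary amino acid is chosen deliberately because a primary amine would be lost by Paal–Knorr pyrrole formation across the C9/C12 4-oxo-aldehyde. The cyclohexenone ring closes by 6-(enolexo)-exo-trig attack of C11 on C6, the only mode open to this carbon, since reaching C9 or either enone beta-carbon would need a three- or four-membered ring or a 5-endo closure, and the cis C7=C8 bond holds C6 within reach. Both stereocentres arise in one hydrogen-bonded half-chair transition state in which the (E)-enamine arm and the ketone oxygen are pseudo-equatorial and the dienyl chain is pseudo-axial, away from the C2' methyl group, which places the hydroxyl trans to the formyl group; the carboxylic acid of the (R)-catalyst should bring the Si face of the ketone onto the Si face of the enamine and so give (1R,6R). The step needs chemoselectivity for the aldehyde enamine over enolisation of the C9 ketone towards C10 (five-ring hydroxycyclopentenone) and over amine conjugate addition: aldehydes form enamines faster than ketones, the cross-conjugated C6 ketone is strongly electrophilic, high dilution disfavours bimolecular paths, and reversible amine addition returns any trans-enedione to the reactive cis isomer. The aldol cannot dehydrate because C6' is quaternary, and it is reduced at once in step 10 so that retro-aldol cannot erode it.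

**Step 10**
Reactants: 18 allyl (2Z,4E)-5-[(1R,6R)-6-formyl-1-hydroxy-2,6-dimethyl-4-oxocyclohex-2-en-1-yl]-3-methylpenta-2,4-dienoate
Product: 19 allyl (2Z,4E)-5-[(1R,6S)-1-hydroxy-6-(hydroxymethyl)-2,6-dimethyl-4-oxocyclohex-2-en-1-yl]-3-methylpenta-2,4-dienoate
Conditions: NaBH(OAc)3, AcOH, MeCN–CH2Cl2, −20 → 0 °C; cold pH 4 buffer work-up; used at once
Reagents that add atoms: none
Why: Acetoxyborohydride reduction is aldehyde-selective and here hydroxyl-assisted (the C1' hydroxyl exchanges onto boron and delivers hydride internally), so enone, esters and diene should stay intact; no stereocentre is touched (C6' becomes S only through the change in CIP priorities), and the weakly acidic medium holds back retro-aldol and oxa-Michael closure of O8' onto C2'.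

**Step 11**
Reactants: 19 allyl (2Z,4E)-5-[(1R,6S)-1-hydroxy-6-(hydroxymethyl)-2,6-dimethyl-4-oxocyclohex-2-en-1-yl]-3-methylpenta-2,4-dienoate; 2 (3S)-3-hydroxy-5-methoxy-3-methyl-5-oxopentanoic acid
Product: 20 allyl (2Z,4E)-5-[(1R,6S)-1-hydroxy-6-({[(3R)-3-hydroxy-5-methoxy-3-methyl-5-oxopentanoyl]oxy}methyl)-2,6-dimethyl-4-oxocyclohex-2-en-1-yl]-3-methylpenta-2,4-dienoate
Conditions: 2 (2 equiv), EDC·HCl, DMAP (0.2 equiv), CH2Cl2, 0 °C
Reagents that add atoms: none
Why: Steglich esterification: only the primary (neopentyl) hydroxyl is acylated, the tertiary hydroxyls are inert, and rapid acyl transfer at 0 °C should outrun the phaseate-type cyclisation; the glutarate stereocentre is not involved (its descriptor changes to R only by CIP priority).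

**Step 12**
Reactants: 20 allyl (2Z,4E)-5-[(1R,6S)-1-hydroxy-6-({[(3R)-3-hydroxy-5-methoxy-3-methyl-5-oxopentanoyl]oxy}methyl)-2,6-dimethyl-4-oxocyclohex-2-en-1-yl]-3-methylpenta-2,4-dienoate
Product: 21 (2Z,4E)-5-[(1R,6S)-1-hydroxy-6-({[(3R)-3-hydroxy-5-methoxy-3-methyl-5-oxopentanoyl]oxy}methyl)-2,6-dimethyl-4-oxocyclohex-2-en-1-yl]-3-methylpenta-2,4-dienoic acid (CNP0274837.1)
Conditions: Pd(PPh3)4 (5 mol%), morpholine, THF, rt, dark
Reagents that add atoms: none
Why: Palladium-catalysed deallylation (Tsuji–Trost allyl transfer): zerovalent palladium ionises only the allyl ester and morpholine traps the allyl fragment, so the methyl ester, the glutarate ester, the tertiary alcohols and the 2Z,4E-diene should remain untouched.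

**Compound list**
1 | dimethyl 3-hydroxy-3-methylglutarate | COC(=O)CC(C)(O)CC(=O)OC | starting material
2 | (3S)-3-hydroxy-5-methoxy-3-methyl-5-oxopentanoic acid | COC(=O)C[C@@](C)(O)CC(=O)O | intermediate
3 | 3-methylfuran-2-carbaldehyde | Cc1ccoc1C=O | starting material
4 | 2-(3-methylfuran-2-yl)-1,3-dioxolane | Cc1ccoc1C1OCCO1 | intermediate
5 | 3-bromo-2-methylprop-1-ene | CC(=C)CBr | starting material
6 | [5-(1,3-dioxolan-2-yl)-4-methylfuran-2-yl]lithium | [Li]c1cc(C)c(o1)C1OCCO1 | intermediate
7 | 2-[3-methyl-5-(2-methylprop-2-en-1-yl)furan-2-yl]-1,3-dioxolane | CC(=C)Cc1cc(C)c(o1)C1OCCO1 | intermediate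
8 | 3-methyl-5-(2-methylprop-2-en-1-yl)furan-2-carbaldehyde | CC(=C)Cc1cc(C)c(C=O)o1 | intermediate
9 | methyl 3-methylbut-2-enoate | COC(=O)C=C(C)C | starting material
10 | lithium 1-methoxy-3-methylbuta-1,3-dien-1-olate | [Li+].COC([O-])=CC(C)=C | intermediate
11 | 4-methyl-6-[3-methyl-5-(2-methylprop-2-en-1-yl)furan-2-yl]-5,6-dihydro-2H-pyran-2-one (racemic) | CC1=CC(=O)OC(C1)c1oc(CC(C)=C)cc1C | intermediate
12 | (2Z,4E)-3-methyl-5-[3-methyl-5-(2-methylprop-2-en-1-yl)furan-2-yl]penta-2,4-dienoic acid | CC(=C)Cc1cc(C)c(o1)/C=C/C(C)=C\C(=O)O | intermediate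
13 | 9-borabicyclo[3.3.1]nonan-9-yl (2Z,4E)-5-{5-[3-(9-borabicyclo[3.3.1]nonan-9-yl)-2-methylpropyl]-3-methylfuran-2-yl}-3-methylpenta-2,4-dienoate (racemic) | CC(CB1C2CCCC1CCC2)Cc1cc(C)c(o1)/C=C/C(C)=C\C(=O)OB1C2CCCC1CCC2 | intermediate
14 | (2Z,4E)-5-[5-(3-hydroxy-2-methylpropyl)-3-methylfuran-2-yl]-3-methylpenta-2,4-dienoic acid (racemic) | CC(CO)Cc1cc(C)c(o1)/C=C/C(C)=C\C(=O)O | intermediate
15 | allyl (2Z,4E)-5-[5-(3-hydroxy-2-methylpropyl)-3-methylfuran-2-yl]-3-methylpenta-2,4-dienoate (racemic) | CC(CO)Cc1cc(C)c(o1)/C=C/C(C)=C\C(=O)OCC=C | intermediate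
16 | allyl (2Z,4E)-3-methyl-5-[3-methyl-5-(2-methyl-3-oxopropyl)furan-2-yl]penta-2,4-dienoate (racemic) | CC(C=O)Cc1cc(C)c(o1)/C=C/C(C)=C\C(=O)OCC=C | intermediate
17 | allyl (2Z,4E,7Z)-3,7,11-trimethyl-6,9,12-trioxododeca-2,4,7-trienoate (racemic at C11) | CC(C=O)CC(=O)/C=C(C)\C(=O)/C=C/C(C)=C\C(=O)OCC=C | intermediate
18 | allyl (2Z,4E)-5-[(1R,6R)-6-formyl-1-hydroxy-2,6-dimethyl-4-oxocyclohex-2-en-1-yl]-3-methylpenta-2,4-dienoate | O=C[C@]1(C)CC(=O)C=C(C)[C@]1(O)/C=C/C(C)=C\C(=O)OCC=C | intermediate
19 | allyl (2Z,4E)-5-[(1R,6S)-1-hydroxy-6-(hydroxymethyl)-2,6-dimethyl-4-oxocyclohex-2-en-1-yl]-3-methylpenta-2,4-dienoate | OC[C@]1(C)CC(=O)C=C(C)[C@]1(O)/C=C/C(C)=C\C(=O)OCC=C | intermediate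
20 | allyl (2Z,4E)-5-[(1R,6S)-1-hydroxy-6-({[(3R)-3-hydroxy-5-methoxy-3-methyl-5-oxopentanoyl]oxy}methyl)-2,6-dimethyl-4-oxocyclohex-2-en-1-yl]-3-methylpenta-2,4-dienoate | COC(=O)C[C@@](C)(O)CC(=O)OC[C@]1(C)CC(=O)C=C(C)[C@]1(O)/C=C/C(C)=C\C(=O)OCC=C | intermediate
21 | (2Z,4E)-5-[(1R,6S)-1-hydroxy-6-({[(3R)-3-hydroxy-5-methoxy-3-methyl-5-oxopentanoyl]oxy}methyl)-2,6-dimethyl-4-oxocyclohex-2-en-1-yl]-3-methylpenta-2,4-dienoic acid | COC(=O)C[C@@](C)(O)CC(=O)OC[C@]1(C)CC(=O)C=C(C)[C@]1(O)/C=C/C(C)=C\C(=O)O | target

**Step count**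
Total: 12 steps. Longest linear sequence: 11 steps (3 → 21, steps 2–12); step 1 is a one-step side branch.

**Steps most likely to fail**

Step 9. The alpha-branched aldehyde forms its proline enamine slowly and as an E/Z mixture, so closure may run with poor facial selectivity at C6' and C1' while amine conjugate addition drains the enedione. The fallback replaces catalyst control by resolution through the enantiopure glutarate unit. From 17 the ring is closed without asymmetric induction by pyrrolidinium acetate in CH2Cl2 (classical enamine aldol cyclisation), which gives 18 as the racemate, that is together with the enantiomeric aldehyde ent-18 F1. Reduction as in step 10 gives 19 together with the enantiomeric diol ent-19 F2. Esterification with 2 as in step 11 turns the pair into 20 and the (1S,6R)-ring diastereomer of 20 F3, which are separated by preparative HPLC; the route is rejoined at 20.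

Step 8. The dioxirane may over-oxidise the free alpha-branched aldehyde or the dienoate, and the 4-oxo-aldehyde may be lost on handling. The fallback masks the aldehyde during ring opening and uses bromonium/hydrolysis chemistry instead of oxygen transfer. From 16, HC(OMe)3, MeOH and PPTS give the dimethyl acetal F4. NBS, NaHCO3 in acetone–H2O at −20 °C opens the furan to the acetal enedione F5. Oxalic acid on wet silica gel in CH2Cl2 releases the aldehyde, and the route is rejoined at 17.

Step 11. Intramolecular oxa-Michael addition of the 8'-hydroxyl to C2' (phaseate formation), or self-acylation of the activated hydroxy acid, may outpace esterification of the hindered neopentyl alcohol. The fallback uses anhydride ring opening in place of carbodiimide coupling. From 19, commercial 3-hydroxy-3-methylglutaric anhydride with pyridine in CH2Cl2 at 0 °C gives the hemi-ester acid F6 as both glutarate epimers. TMSCHN2 in toluene–MeOH methylates the free acid (the dienoic acid is still allyl-protected) to 20 and the (3S)-glutarate epimer of 20 F7, which are separated by preparative HPLC; the route is rejoined at 20.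

**Further compounds**
F1 | step 9 | allyl (2Z,4E)-5-[(1S,6S)-6-formyl-1-hydroxy-2,6-dimethyl-4-oxocyclohex-2-en-1-yl]-3-methylpenta-2,4-dienoate (ent-18) | O=C[C@@]1(C)CC(=O)C=C(C)[C@@]1(O)/C=C/C(C)=C\C(=O)OCC=C
F2 | step 9 | allyl (2Z,4E)-5-[(1S,6R)-1-hydroxy-6-(hydroxymethyl)-2,6-dimethyl-4-oxocyclohex-2-en-1-yl]-3-methylpenta-2,4-dienoate (ent-19) | OC[C@@]1(C)CC(=O)C=C(C)[C@@]1(O)/C=C/C(C)=C\C(=O)OCC=C
F3 | step 9 | allyl (2Z,4E)-5-[(1S,6R)-1-hydroxy-6-({[(3R)-3-hydroxy-5-methoxy-3-methyl-5-oxopentanoyl]oxy}methyl)-2,6-dimethyl-4-oxocyclohex-2-en-1-yl]-3-methylpenta-2,4-dienoate | COC(=O)C[C@@](C)(O)CC(=O)OC[C@@]1(C)CC(=O)C=C(C)[C@@]1(O)/C=C/C(C)=C\C(=O)OCC=C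
F4 | step 8 | allyl (2Z,4E)-5-[5-(3,3-dimethoxy-2-methylpropyl)-3-methylfuran-2-yl]-3-methylpenta-2,4-dienoate (racemic) | COC(OC)C(C)Cc1cc(C)c(o1)/C=C/C(C)=C\C(=O)OCC=C
F5 | step 8 | allyl (2Z,4E,7Z)-12,12-dimethoxy-3,7,11-trimethyl-6,9-dioxododeca-2,4,7-trienoate (racemic) | COC(OC)C(C)CC(=O)/C=C(C)\C(=O)/C=C/C(C)=C\C(=O)OCC=C
F6 | step 11 | 5-({(1S,6R)-6-[(1E,3Z)-5-(allyloxy)-3-methyl-5-oxopenta-1,3-dien-1-yl]-6-hydroxy-1,5-dimethyl-3-oxocyclohex-4-en-1-yl}methoxy)-3-hydroxy-3-methyl-5-oxopentanoic acid (both C3 epimers) | OC(=O)CC(C)(O)CC(=O)OC[C@]1(C)CC(=O)C=C(C)[C@]1(O)/C=C/C(C)=C\C(=O)OCC=C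
F7 | step 11 | allyl (2Z,4E)-5-[(1R,6S)-1-hydroxy-6-({[(3S)-3-hydroxy-5-methoxy-3-methyl-5-oxopentanoyl]oxy}methyl)-2,6-dimethyl-4-oxocyclohex-2-en-1-yl]-3-methylpenta-2,4-dienoate | COC(=O)C[C@](C)(O)CC(=O)OC[C@]1(C)CC(=O)C=C(C)[C@]1(O)/C=C/C(C)=C\C(=O)OCC=C
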